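**Plan**

1. Retrosynthesis: remove the C6 angelate and the C11=C13 methylene, then cut C1–C2, C3–C4 and C1–O of the 7-oxabicyclo[2.2.1]heptane in one stroke. This leaves a trans-1,2 pair CHO (C1, on quaternary C10) / COCH3 (C4, on C5) on ring B plus a two-carbon dipolarophile. Further cuts: lactone O–C8 (epoxide opening), C7–C11 (Ireland–Claisen), C10–C1 and C5–C4 (conjugate addition/enolate alkylation of a 4-silyloxy-2-methylcyclohexenone).
2. Forward order: ring B (from a p-quinone monoketal) → γ-lactone → in the key step first the ylide ring O/C1/C10/C5/C4, then last the ring O/C1/C2/C3/C4 by [3+2] addition of an ethylene equivalent.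
3. Enabling feature: C1 and C4, the two carbons on the bridging oxygen, are 1,4-related through C10–C5 and so form a latent cyclic carbonyl ylide. C10 is quaternary, so a carbene at C1 has no β-hydrogen and is captured by the C4 ketone oxygen. C2 and C3 are bare CH2 groups.
4. Stereochemistry: C6 by CBS reduction; C5 anti to OTBS and C10 anti to the C5 vinyl group; C9→C7 by suprafacial [3,3] shift; C8/C9 by α-epoxidation and trans-diaxial opening; C1/C4 by attack on the H-5 face of the ylide.
5. Helpers, all removed later: dimethyl acetal (C1), vinyl as masked acetyl (C4/C15), two phenylsulfonyl groups (C2/C3), TBS on O6.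

Key step: step 16

Assumption: the target is taken exactly as drawn, with H-5 trans to the C10 methyl and the C1–O–C4 bridge on the methyl face. The oxanorbornane is therefore exo/endo (trans) annulated to ring B and strained, so it is made under kinetic control.

Locants: eudesmane numbering of the target is used throughout. Ring B = C5–C10; C14 = CH3 on C10; C15 = CH3 on C4; lactone = C7–C11–C12(=O)–O–C8. β = the face of the C10 methyl, α = the opposite face.

**Route**

Step 1
Reactants: 1 4-methoxy-3-methylphenol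
Product: 2 4,4-dimethoxy-3-methylcyclohexa-2,5-dien-1-one
Conditions: PhI(OAc)2, MeOH, 0 °C
Reagents that add atoms: methanol (CO)
Why: Oxidative dearomatisation of a p-methoxyphenol with PhI(OAc)2 in methanol traps the phenoxenium ion at C4 and gives the p-quinone monoketal.

Step 2
Reactants: 2 4,4-dimethoxy-3-methylcyclohexa-2,5-dien-1-one
Product: 3 4,4-dimethoxy-3-methylcyclohex-2-en-1-one
Conditions: H2 (1 atm), RhCl(PPh3)3 (cat.), benzene, rt
Reagents that add atoms: none
Why: Homogeneous hydrogenation with Wilkinson's catalyst should be selective for the less hindered disubstituted C5=C6 bond and leave the trisubstituted methyl-bearing enone.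

Step 3
Reactants: 3 4,4-dimethoxy-3-methylcyclohex-2-en-1-one
Product: 4 (S)-4,4-dimethoxy-3-methylcyclohex-2-en-1-ol
Conditions: (R)-Me-CBS (cat.), BH3·SMe2, THF, −20 °C; MeOH
Reagents that add atoms: none
Why: Corey–Bakshi–Shibata 1,2-reduction with the alkenyl arm as the large group should set the carbinol centre (later C6) as S with the (R)-catalyst, by analogy with aryl ketones.

Step 4
Reactants: 4 (S)-4,4-dimethoxy-3-methylcyclohex-2-en-1-ol
Product: 5 (S)-1-(tert-butyldimethylsilyloxy)-4,4-dimethoxy-3-methylcyclohex-2-ene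
Conditions: TBSCl, imidazole, DMF, rt
Reagents that add atoms: tert-butyldimethylsilyl chloride (C[Si](C)(Cl)C(C)(C)C)
Why: Standard silylation of a secondary allylic alcohol; the bulky silyl ether is the control element for the next C–C bond.

Step 5
Reactants: 5 (S)-1-(tert-butyldimethylsilyloxy)-4,4-dimethoxy-3-methylcyclohex-2-ene
Product: 6 (S)-4-(tert-butyldimethylsilyloxy)-2-methylcyclohex-2-en-1-one (C1 = C9, C2 = C10, C3 = C5, C4 = C6 of the target)
Conditions: PPTS (cat.), acetone/H2O, rt
Reagents that add atoms: water (O)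
Why: Mild acid hydrolysis of the allylic dimethyl ketal unveils the enone without touching the silyl ether or the stereocentre.

Step 6
Reactants: 6 (S)-4-(tert-butyldimethylsilyloxy)-2-methylcyclohex-2-en-1-one; 7 vinylmagnesium bromide
Product: 8 trans-4-(tert-butyldimethylsilyloxy)-2-methyl-1-(trimethylsilyloxy)-3-vinylcyclohex-1-ene (5β-vinyl, 6α-OTBS, C9=C10 enol ether)
Conditions: CuBr·SMe2 (cat.), TMSCl, HMPA, THF, −78 °C; Et3N
Reagents that add atoms: chlorotrimethylsilane (C[Si](C)(C)Cl)
Why: Copper-catalysed conjugate addition accelerated by TMSCl puts the vinyl group on C5 axially and anti to the pseudoaxial γ-silyloxy group, and traps the enolate regiospecifically as the silyl enol ether.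

Step 7
Reactants: 8 the silyl enol ether; 9 trimethyl orthoformate
Product: 10 ring-B ketone (C9=O) with 10β-methyl, 10α-dimethoxymethyl (C1), 5β-vinyl and 6α-OTBS
Conditions: TMSOTf (cat.), CH2Cl2, −78 °C
Reagents that add atoms: none
Why: Mukaiyama-type (Noyori TMSOTf) addition of the enol ether to the dimethoxycarbenium ion; the electrophile attacks C10 anti to the adjacent vinyl group, the trans,trans pattern of a Noyori three-component coupling, and sets the quaternary centre.

Step 8
Reactants: 10 the ring-B ketone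
Product: 11 the C7=C8 enone of 10
Conditions: IBX, 4-methoxypyridine N-oxide, DMSO, rt
Reagents that add atoms: none
Why: IBX dehydrogenation (Nicolaou) of a ketone that can enolise only towards C8, because C10 is quaternary.

Step 9
Reactants: 11 the enone
Product: 12 the 9β-allylic alcohol (C7=C8)
Conditions: NaBH4, CeCl3·7H2O, MeOH, −78 °C
Reagents that add atoms: none
Why: Luche 1,2-reduction; hydride should attack C9 axially from the α face, anti to the pseudoaxial C10 methyl, giving the 9β-alcohol.

Step 10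
Reactants: 12 the 9β-allylic alcohol; 13 acetic anhydride
Product: 14 the 9β-acetate
Conditions: pyridine, DMAP (cat.), CH2Cl2, rt
Reagents that add atoms: none
Why: DMAP-catalysed acetylation places the two carbons that become C11 and C12 on O9.

Step 11
Reactants: 14 the 9β-acetate
Product: 17 the 7β-carboxymethyl Δ8(9) acid, via silyl ketene acetal 15 (not isolated), via trimethylsilyl ester 16 (not isolated)
Conditions: LDA, TMSCl/Et3N, THF, −78 °C → 65 °C; aq. NH4Cl
Reagents that add atoms: chlorotrimethylsilane (C[Si](C)(C)Cl; its silicon stays only in 15 and 16)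
Why: Ireland–Claisen [3,3]-sigmatropic rearrangement; bond formation is suprafacial, so the 9β C–O bond is exchanged for a 7β C–C bond and the alkene moves to C8=C9.

Step 12
Reactants: 17 the Δ8(9) acid
Product: 19 the cis-fused γ-lactone (8β-O) with 9α-OH, via 8α,9α-epoxy acid 18 (not isolated)
Conditions: mCPBA, CH2Cl2, 0 °C → rt
Reagents that add atoms: meta-chloroperbenzoic acid (O=C(OO)c1cccc(Cl)c1)
Why: Prilezhaev epoxidation on the α face (the β face is screened by the pseudoaxial C10 methyl), then 5-exo trans-diaxial (Fürst–Plattner) opening at C8 by the carboxyl group sets C8 and C9; the monosubstituted vinyl group reacts much more slowly with the peracid.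

Step 13
Reactants: 19 the hydroxy lactone
Product: 20 the C4 methyl ketone (5β-acetyl)
Conditions: PdCl2 (cat.), CuCl, O2, DMF/H2O, rt
Reagents that add atoms: water (O)
Why: Tsuji–Wacker oxidation of the terminal vinyl group with Markovnikov selectivity gives the acetyl group (C4, C15).

Step 14
Reactants: 20 the methyl ketone
Product: 21 the keto aldehyde (C1H=O on C10, C4 acetyl on C5, trans)
Conditions: PPTS (cat.), THF/H2O, 45 °C
Reagents that add atoms: water (O)
Why: Acid hydrolysis of the dimethyl acetal frees the C1 aldehyde, which cannot enolise because C10 is quaternary.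

Step 15
Reactants: 21 the keto aldehyde
Product: 22 the C1 N-[2-(trifluoromethyl)phenylsulfonyl]hydrazone
Conditions: 2-(trifluoromethyl)benzenesulfonohydrazide (1.0 equiv), MeOH, 0 °C
Reagents that add atoms: 2-(trifluoromethyl)benzenesulfonohydrazide (NNS(=O)(=O)c1ccccc1C(F)(F)F)
Why: Condensation should be selective for the aldehyde over the hindered methyl ketone at 0 °C and gives a sulfonylhydrazone that releases the diazoalkane at low temperature (Bamford–Stevens type).

Step 16
Reactants: 22 the sulfonylhydrazone; 23 (E)-1,2-bis(phenylsulfonyl)ethene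
Product: 26 the 1β,4β-epoxy cycloadduct with trans phenylsulfonyl groups on C2 and C3 (either trans diastereomer), via diazoalkane 24 (not isolated), via carbonyl ylide 25 (not isolated)
Conditions: NaH, THF, −40 → −10 °C; filtered cold solution added slowly to Rh2(OAc)4 (2 mol %) and 23 (3 equiv), CH2Cl2, 0 °C → rt
Reagents that add atoms: none
Why: Proposed new method: the hydrazone salt loses sulfinate to give diazoalkane 24, Rh2(OAc)4 turns it into a carbenoid at C1 which has no β-hydrogen (C10 is quaternary) and is therefore captured by the oxygen of the trans-disposed C4 ketone (5-membered closure of ring O/C1/C10/C5/C4) to give ylide 25, and 25 adds 23 in a concerted suprafacial [3+2] that forms C1–C2 and C3–C4 and closes ring O/C1/C2/C3/C4 last. The closest known reaction types are the Padwa Rh(II) tandem cyclisation–cycloaddition of keto diazocarbonyl compounds, isobenzofuran formation from o-acylaryl carbenes made from sulfonylhydrazone salts, and cycloadditions of non-stabilised carbonyl ylides with electron-poor alkenes; new here is a non-stabilised alkyl carbene from an aldehyde sulfonylhydrazone as the ylide source. C1 and C4 are set together by the face of the ylide that is attacked: the α face carries only H-5 and C9 with its small free hydroxyl, whereas the β face is closed by the C10 methyl and by C6 with its OTBS group, so the two-carbon bridge should enter α and the oxygen bridge end up β. The step needs ylide formation to win over pyrazoline formation from 24 and 23, O–H insertion at O9 and a 1,4-hydrogen shift in 25 (C15–H to C1); cold generation of 24, slow addition to the catalyst and an excess of a very reactive symmetrical dipolarophile are meant to secure this. The strain of the trans-annulated oxanorbornane is paid by an exothermic, irreversible cycloaddition and cannot be lost by equilibration.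

Step 17
Reactants: 26 the bis-sulfone cycloadduct
Product: 27 the 7-oxanorbornene (C2=C3)
Conditions: 6% Na(Hg), Na2HPO4, MeOH/THF, −20 °C
Reagents that add atoms: none
Why: Reductive elimination of a vicinal disulfone with sodium amalgam (bis-sulfone as acetylene equivalent); loss of the second sulfinate should be faster than β-elimination of the bridging oxygen.

Step 18
Reactants: 27 the oxanorbornene
Product: 28 the saturated 1β,4β-epoxy lactone (6α-OTBS, 9α-OH, C11 = CH2)
Conditions: H2 (1 atm), Pd/C, EtOAc, rt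
Reagents that add atoms: none
Why: Catalytic hydrogenation of the strained C2=C3 bond; no stereocentre is created.

Step 19
Reactants: 28 the saturated lactone; 29 N,N-dimethylmethyleneiminium iodide (Eschenmoser's salt)
Product: 32 the α-methylene lactone (6α-OTBS, 9α-OH), via Mannich base 30 (not isolated), via trimethylammonium iodide 31 (not isolated)
Conditions: LDA (2.2 equiv), THF, −78 °C, then 29; MeI, MeOH/CH2Cl2, rt; aq. NaHCO3
Reagents that add atoms: iodomethane (CI; its methyl stays only in 31)
Why: Eschenmoser methylenation: Mannich aminomethylation of the lactone enolate, N-methylation and Hofmann-type elimination give the exocyclic C11=C13 bond.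

Step 20
Reactants: 32 the silyl ether
Product: 33 the 6α,9α-diol
Conditions: HF·pyridine, THF/pyridine, 0 °C → rt
Reagents that add atoms: none
Why: Buffered fluoride desilylation, conditions that spare the α-methylene lactone.

Step 21
Reactants: 33 the diol; 34 angelic acid
Product: 36 the target CNP0328162.1, via angelic 2,4,6-trichlorobenzoic anhydride 35 (not isolated)
Conditions: 34, 2,4,6-trichlorobenzoyl chloride, Et3N, toluene, rt; then 33, toluene, 80 °C
Reagents that add atoms: 2,4,6-trichlorobenzoyl chloride (O=C(Cl)c1c(Cl)cc(Cl)cc1Cl; stays only in 35)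
Why: Yamaguchi-type esterification through the mixed anhydride without DMAP, the usual way to avoid Z→E isomerisation of angelates; the equatorial 6α-OH should react in preference to the axial 9α-OH, which is flanked by quaternary C10 and by C8.

**Compound list**

1 | 4-methoxy-3-methylphenol | Cc1cc(O)ccc1OC | starting material
2 | 4,4-dimethoxy-3-methylcyclohexa-2,5-dien-1-one | CC1=CC(=O)C=CC1(OC)OC | intermediate
3 | 4,4-dimethoxy-3-methylcyclohex-2-en-1-one | CC1=CC(=O)CCC1(OC)OC | intermediate
4 | (S)-4,4-dimethoxy-3-methylcyclohex-2-en-1-ol | CC1=C[C@@H](O)CCC1(OC)OC | intermediate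
5 | TBS ether of 4 | CC1=C[C@@H](O[Si](C)(C)C(C)(C)C)CCC1(OC)OC | intermediate
6 | (S)-4-(tert-butyldimethylsilyloxy)-2-methylcyclohex-2-en-1-one | CC1=C[C@@H](O[Si](C)(C)C(C)(C)C)CCC1=O | intermediate
7 | vinylmagnesium bromide | C=C[Mg]Br | starting material
8 | silyl enol ether (5β-vinyl, 6α-OTBS) | CC1=C(O[Si](C)(C)C)CC[C@H](O[Si](C)(C)C(C)(C)C)[C@H]1C=C | intermediate
9 | trimethyl orthoformate | COC(OC)OC | starting material
10 | ring-B ketone with quaternary C10 | C[C@]1(C(OC)OC)[C@H](C=C)[C@@H](O[Si](C)(C)C(C)(C)C)CCC1=O | intermediate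
11 | C7=C8 enone | C[C@]1(C(OC)OC)[C@H](C=C)[C@@H](O[Si](C)(C)C(C)(C)C)C=CC1=O | intermediate
12 | 9β-allylic alcohol | C[C@]1(C(OC)OC)[C@H](C=C)[C@@H](O[Si](C)(C)C(C)(C)C)C=C[C@@H]1O | intermediate
13 | acetic anhydride | CC(=O)OC(C)=O | starting material
14 | 9β-acetate | C[C@]1(C(OC)OC)[C@H](C=C)[C@@H](O[Si](C)(C)C(C)(C)C)C=C[C@@H]1OC(C)=O | intermediate
15 | silyl ketene acetal | C[C@]1(C(OC)OC)[C@H](C=C)[C@@H](O[Si](C)(C)C(C)(C)C)C=C[C@@H]1OC(=C)O[Si](C)(C)C | intermediate
16 | trimethylsilyl ester | C[C@]1(C(OC)OC)[C@H](C=C)[C@@H](O[Si](C)(C)C(C)(C)C)[C@H](CC(=O)O[Si](C)(C)C)C=C1 | intermediate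
17 | 7β-carboxymethyl Δ8(9) acid | C[C@]1(C(OC)OC)[C@H](C=C)[C@@H](O[Si](C)(C)C(C)(C)C)[C@H](CC(=O)O)C=C1 | intermediate
18 | 8α,9α-epoxy acid | C[C@]1(C(OC)OC)[C@H](C=C)[C@@H](O[Si](C)(C)C(C)(C)C)[C@H](CC(=O)O)[C@H]2O[C@@H]12 | intermediate
19 | hydroxy lactone (8β-O, 9α-OH) | C[C@]1(C(OC)OC)[C@H](C=C)[C@@H](O[Si](C)(C)C(C)(C)C)[C@@H]2CC(=O)O[C@@H]2[C@H]1O | intermediate
20 | C4 methyl ketone | C[C@]1(C(OC)OC)[C@H](C(C)=O)[C@@H](O[Si](C)(C)C(C)(C)C)[C@@H]2CC(=O)O[C@@H]2[C@H]1O | intermediate
21 | keto aldehyde | C[C@]1(C=O)[C@H](C(C)=O)[C@@H](O[Si](C)(C)C(C)(C)C)[C@@H]2CC(=O)O[C@@H]2[C@H]1O | intermediate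
22 | C1 N-[2-(trifluoromethyl)phenylsulfonyl]hydrazone | C[C@]1(/C=N/NS(=O)(=O)c3ccccc3C(F)(F)F)[C@H](C(C)=O)[C@@H](O[Si](C)(C)C(C)(C)C)[C@@H]2CC(=O)O[C@@H]2[C@H]1O | intermediate
23 | (E)-1,2-bis(phenylsulfonyl)ethene | O=S(=O)(/C=C/S(=O)(=O)c1ccccc1)c1ccccc1 | starting material
24 | diazoalkane | C[C@]1(C=[N+]=[N-])[C@H](C(C)=O)[C@@H](O[Si](C)(C)C(C)(C)C)[C@@H]2CC(=O)O[C@@H]2[C@H]1O | intermediate
25 | cyclic carbonyl ylide | C[C@]12[CH-][O+]=C(C)[C@@H]1[C@@H](O[Si](C)(C)C(C)(C)C)[C@@H]3CC(=O)O[C@@H]3[C@H]2O | intermediate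
26 | bis-sulfone cycloadduct | C1C(=O)O[C@H]2[C@@H]1[C@H](O[Si](C)(C)C(C)(C)C)[C@@H]1[C@@](C)([C@@H]2O)[C@H]2C(S(=O)(=O)c3ccccc3)C(S(=O)(=O)c3ccccc3)[C@]1(C)O2 | intermediate
27 | 7-oxanorbornene | C1C(=O)O[C@H]2[C@@H]1[C@H](O[Si](C)(C)C(C)(C)C)[C@@H]1[C@@](C)([C@@H]2O)[C@H]2C=C[C@]1(C)O2 | intermediate
28 | saturated 1β,4β-epoxy lactone | C1C(=O)O[C@H]2[C@@H]1[C@H](O[Si](C)(C)C(C)(C)C)[C@@H]1[C@@](C)([C@@H]2O)[C@H]2CC[C@]1(C)O2 | intermediate
29 | N,N-dimethylmethyleneiminium iodide | C=[N+](C)C.[I-] | starting material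
30 | Mannich base (C11 epimers) | CN(C)CC1C(=O)O[C@H]2[C@@H]1[C@H](O[Si](C)(C)C(C)(C)C)[C@@H]1[C@@](C)([C@@H]2O)[C@H]2CC[C@]1(C)O2 | intermediate
31 | trimethylammonium iodide | C[N+](C)(C)CC1C(=O)O[C@H]2[C@@H]1[C@H](O[Si](C)(C)C(C)(C)C)[C@@H]1[C@@](C)([C@@H]2O)[C@H]2CC[C@]1(C)O2.[I-] | intermediate
32 | α-methylene lactone, 6-O-TBS | C=C1C(=O)O[C@H]2[C@@H]1[C@H](O[Si](C)(C)C(C)(C)C)[C@@H]1[C@@](C)([C@@H]2O)[C@H]2CC[C@]1(C)O2 | intermediate
33 | 6α,9α-diol | C=C1C(=O)O[C@H]2[C@@H]1[C@H](O)[C@@H]1[C@@](C)([C@@H]2O)[C@H]2CC[C@]1(C)O2 | intermediate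
34 | angelic acid | C/C=C(/C)C(=O)O | starting material
35 | angelic 2,4,6-trichlorobenzoic anhydride | C/C=C(/C)C(=O)OC(=O)c1c(Cl)cc(Cl)cc1Cl | intermediate
36 | CNP0328162.1 | C=C1C(=O)O[C@H]2[C@@H]1[C@H](OC(=O)/C(C)=C\C)[C@@H]1[C@@](C)([C@@H]2O)[C@H]2CC[C@]1(C)O2 | target

Total step count: 21. Longest linear sequence: 21 steps (from 1).

**Steps most likely to fail**

1. Step 16 (Proposed new method). The carbenoid may be diverted before it reaches the ketone oxygen (azine formation, carbene dimerisation, direct diazo–alkene cycloaddition, O–H insertion). The ylide may collapse by proton shift before it is trapped, or the dipolarophile may add to the wrong face. Fallback with known chemistry, from 21 back to 28: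
   - Reagent-controlled Brown allylboration of the aldehyde (B-allyldiisopinocampheylborane, −78 °C; the methyl ketone is left alone) gives the 1β-configured homoallylic alcohol F1.
   - Lombardo methylenation (CH2Br2, Zn, TiCl4) of the C4 ketone gives the isopropenyl compound F2.
   - Ring-closing metathesis (Grubbs II) closes the carbocycle to the 1β-hydroxy-Δ3 alkene F3.
   - Iodoetherification (I2, NaHCO3, MeCN), a kinetically controlled anti addition in which O1 attacks C4 from the β face, gives the 3α-iodo-1β,4β-ether F4.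
   - Bu3SnH/AIBN removes the iodine and gives 28.

2. Step 11. The rearrangement needs the ring-B conformer with the C9–O bond pseudoaxial, which puts the vinyl and acetal groups axial, so the ketene acetal may decompose by elimination before the [3,3] shift occurs. Fallback from 11 back to 17, delivering hydrogen instead of carbon to C7:
   - Mukaiyama–Michael addition of 1-(tert-butyldimethylsilyloxy)-1-methoxyethene (cat. TBSOTf) gives the silyl enol ether F5 (configuration at C7 irrelevant).
   - Saegusa–Ito oxidation (Pd(OAc)2) gives the β-substituted enone F6.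
   - Conjugate reduction with Stryker's reagent should add hydride to C7 axially from the α face and place the side chain β, giving ketone F7.
   - KHMDS/PhNTf2 gives enol triflate F8.
   - Pd(OAc)2/PPh3/HCO2H/Bu3N reduction gives the alkene ester F9.
   - LiOH hydrolysis gives 17.

3. Step 21. Acylation may go to the wrong hydroxyl or to both, or the angelate may isomerise to the tiglate during a slow esterification. Fallback from 32 back to 36, masking O9 instead of relying on site selectivity:
   - 2,2,2-Trichloroethyl chloroformate/pyridine/DMAP gives the 9-O-Troc carbonate F10.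
   - HF·pyridine gives the 6-alcohol F11.
   - The same mixed-anhydride angeloylation, now with a single free hydroxyl, gives the angelate F12.
   - Zn/AcOH removes the Troc group and gives 36.

Further compounds
F1 | step 16 | 1β-hydroxy homoallylic alcohol (allyl on C1) | C[C@]1([C@H](O)CC=C)[C@H](C(C)=O)[C@@H](O[Si](C)(C)C(C)(C)C)[C@@H]2CC(=O)O[C@@H]2[C@H]1O
F2 | step 16 | isopropenyl/allyl diene | C[C@]1([C@H](O)CC=C)[C@H](C(C)=C)[C@@H](O[Si](C)(C)C(C)(C)C)[C@@H]2CC(=O)O[C@@H]2[C@H]1O
F3 | step 16 | 1β-hydroxy-Δ3 trans-decalin lactone | C1C(=O)O[C@H]2[C@@H]1[C@H](O[Si](C)(C)C(C)(C)C)[C@@H]1[C@@](C)([C@@H]2O)[C@H](O)CC=C1C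
F4 | step 16 | 3α-iodo-1β,4β-epoxy lactone | C1C(=O)O[C@H]2[C@@H]1[C@H](O[Si](C)(C)C(C)(C)C)[C@@H]1[C@@](C)([C@@H]2O)[C@H]2C[C@@H](I)[C@]1(C)O2
F5 | step 11 | Mukaiyama–Michael silyl enol ether | C[C@]1(C(OC)OC)[C@H](C=C)[C@@H](O[Si](C)(C)C(C)(C)C)C(CC(=O)OC)C=C1O[Si](C)(C)C(C)(C)C
F6 | step 11 | β-substituted enone | C[C@]1(C(OC)OC)[C@H](C=C)[C@@H](O[Si](C)(C)C(C)(C)C)C(CC(=O)OC)=CC1=O
F7 | step 11 | 7β-(methoxycarbonylmethyl) ketone | C[C@]1(C(OC)OC)[C@H](C=C)[C@@H](O[Si](C)(C)C(C)(C)C)[C@H](CC(=O)OC)CC1=O
F8 | step 11 | enol triflate | C[C@]1(C(OC)OC)[C@H](C=C)[C@@H](O[Si](C)(C)C(C)(C)C)[C@H](CC(=O)OC)C=C1OS(=O)(=O)C(F)(F)F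
F9 | step 11 | Δ8(9) methyl ester | C[C@]1(C(OC)OC)[C@H](C=C)[C@@H](O[Si](C)(C)C(C)(C)C)[C@H](CC(=O)OC)C=C1
F10 | step 21 | 9-O-Troc, 6-O-TBS α-methylene lactone | C=C1C(=O)O[C@H]2[C@@H]1[C@H](O[Si](C)(C)C(C)(C)C)[C@@H]1[C@@](C)([C@@H]2OC(=O)OCC(Cl)(Cl)Cl)[C@H]2CC[C@]1(C)O2
F11 | step 21 | 9-O-Troc 6-alcohol | C=C1C(=O)O[C@H]2[C@@H]1[C@H](O)[C@@H]1[C@@](C)([C@@H]2OC(=O)OCC(Cl)(Cl)Cl)[C@H]2CC[C@]1(C)O2
F12 | step 21 | 9-O-Troc 6-O-angelate | C=C1C(=O)O[C@H]2[C@@H]1[C@H](OC(=O)/C(C)=C\C)[C@@H]1[C@@](C)([C@@H]2OC(=O)OCC(Cl)(Cl)Cl)[C@H]2CC[C@]1(C)O2
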